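1. Carry 0.345 h⁻¹: the fall constant λ of L, the natural logarithm of the ratio of two L readings, the highest reading and a later one, divided by the time between them, read in the elm run between 60.0 min and 120 min.

| flask | D | E | temperature | remark | time |
|---|---|---|---|---|---|
| larch | 0.50 M | 0.30 M | 8 °C | run made earlier |  |
| elm | 0.50 M | 0.45 M | 35 °C | run made earlier |  |
| birch | 0.25 M | 0.60 M | 8 °C | run made earlier |  |
| spring | 0.50 M | 0.600 M | 20 °C |  | 3.0 h |
| noon | 0.50 M | 0.600 M | 45 °C |  | 3.0 h |
| midnight | 0.50 M | 0.600 M | −5 °C |  | 3.0 h |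

larch run (percent of the D charged)

| time / h | L / % |
|---|---|
| 0.417 | 3 |
| 0.833 | 5 |
| 2.00 | 12 |
| 4.00 | 17 |
| 8.00 | 19 |

elm run (percent of the D charged)

| time / min | L / % |
|---|---|
| 8.00 | 9 |
| 15.0 | 20 |
| 30.0 | 22 |
| 60.0 | 24 |
| 120 | 17 |

birch run (percent of the D charged)

| time / h | L / % |
|---|---|
| 0.667 | 13 |
| 1.50 | 24 |
| 2.50 | 26 |
| 5.00 | 33 |
| 8.00 | 36 |

(scatter of a reading: 1.5 percentage points)

- what was read earlier has a scatter of 1.5 percentage points, one standard deviation

- the flask with the highest amount of L, in percent of the D charged ("all alike" if they lie within 1.5 percentage points) (spring / noon / midnight / all alike)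
- final L, as a percentage of the D charged, in spring
- final L, as a percentage of the D charged, in noon
- final L, as a percentage of the D charged, in midnight

2. Larch and birch still end higher than their previous readings, so they give no λ, and I reckon noon through elm. Take the elm reading of 24% as the large term and compute only the correction, the fall over the time up to 3.0 h: 12.0%.

3. Objection: each reading scatters by 1.5 percentage points, and the peak's place is loose. Starting from the 30.0 min reading instead gives λ = 0.172 h⁻¹ and 14.3%, a shift of 2.3 points, so the estimate is no sharper than that and becomes the upper end of a range.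

4. Objection: noon is hotter than elm, so λ may be larger there. The average rate of rise of L up to the second reading, divided by the starting concentration of E, in elm is 8.89 times that in larch. Taken as a constant factor per degree, that multiplies λ by 2.25 for noon, giving 0.774 h⁻¹ and 5.10%. For spring the same scaling gives 0.102 h⁻¹. But a fall need not speed up like a rise, so I commit to noon between 5.10% and 14.3%.

5. The forecast names spring, with 31% in spring, 18% in noon and 15% in midnight; of noon it says “E is almost exhausted”. Its noon value lies above my range.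

6. The flasks give 26.4% in spring, the highest, 7.38% in noon and 12.8% in midnight.

    E → Q (k = 0.0380 h⁻¹, Ea = 109 kJ mol⁻¹)
    L ⇌ G (K = 1.20, k = 0.0180 h⁻¹, Ea = 89.0 kJ mol⁻¹, ΔH = −46.0 kJ mol⁻¹)
    D + E → X + Z (k = 0.420 L mol⁻¹ h⁻¹, Ea = 65.0 kJ mol⁻¹)
    E + X → J + Z (k = 0.310 L mol⁻¹ h⁻¹, Ea = 75.0 kJ mol⁻¹)
    D + E ⇌ L + Z (K = 0.570, k = 0.770 L mol⁻¹ h⁻¹, Ea = 56.0 kJ mol⁻¹, ΔH = 33.0 kJ mol⁻¹)
    E + L → J + Z (k = 0.0190 L mol⁻¹ h⁻¹, Ea = 72.0 kJ mol⁻¹)
    (constants at 20 °C)

7. Noon has not come to rest at 3.0 h: from 1.50 h L fell from 15.3% to 7.38%, so λ = 0.488 h⁻¹, while E, the limiting reagent there, reached 1.75% of its charge. Nor has spring: its scaled λ carries 26.4% to 1.66% at 30.0 h, and the flask holds 0.572%. Noon's λ carries 7.38% to <0.001%, and at ten times the time the flask holds 0% L, with D up from 49.1% to 55.3%.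

All runs come from a simulation for an exercise; noise was put on by code.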